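The numbers in the tables are simulated on assumed constants; scatter was added.

Put your care into the charge of J, not into the time.

| setting | south-west | south-east | dusk | midnight |
|---|---|---|---|---|
| X | 0.0050 M | 0.0050 M | 0.0050 M | 0.0030 M |
| J | 3.4 mM | 2.5 mM | 5.00 mM | 5.00 mM |
| remark | run made earlier | run made earlier |  |  |
| time |  |  | 8.0 min | 30 min |

- south-west (time / s: D / %): 10.0: 13.7; 20.0: 28.7; 30.0: 45.7; 50.0: 58.4; 80.0: 60.3; 90.0: 61.3
- south-east (time / s: D / %): 15.0: 21.6; 30.0: 46.0; 50.0: 58.8; 60.0: 60.8; 80.0: 62.4; 90.0: 62.6

(each reading ± 0.5 percentage points)

- X is a solid; its amount is given per volume of the solution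
- the analysis behind the earlier runs scatters by 0.5 percentage points, standard deviation
- at the start none of X is in solution
- in a conversion E counts as not yet reacted
- what has only dissolved of X counts as not reacted

* the flask that ends with the higher amount of D, in percent of the X charged, or "neither" when 2 percentage points or less lies between them (dusk / midnight / neither)
* final D, as a percentage of the X charged, in dusk
* final D, as a percentage of the X charged, in midnight

Take the time first. Over the last 10.0 s of the earlier runs D gains 1 percentage point in south-west and 0.2 points in south-east, against a scatter of 0.5 points. Dusk gets 9.60 times the 50.0 s by which both runs have bent over, and midnight 36.0 times, so I count both flasks as finished. Both runs hold 0.0050 M of X, so its effect can't be read, and I assume the percentage ignores it. That leaves J, the setting the runs vary.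

Now count turnovers. The price of D is how many X you charge per D you get, one over the final fraction. If a rival path runs in proportion to [J] (pseudo-first-order) beside a path that doesn't, the price climbs in a straight line with [J], as long as [J] stays near its charge. The prices 1.60 in south-east and 1.63 in south-west give 0.0376 mM⁻¹, the rise in price per unit of [J], which I call the J toll. It is rough: the two readings lie 1.3 points apart, against a scatter of 0.5 points. With 1.50 as the price at zero J, the 5.00 mM of both flasks gives me 59.1% in each, so neither leads.

The forecast says neither, with 63% and 63%, above my figure, holding that “more J shouldn't help”.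

The flasks give neither: 57.7% in dusk and 57.4% in midnight.

    Z + J → Q (k = 3.40 M⁻¹ s⁻¹)
    Z → D (k = 0.0550 s⁻¹)
    X ⇌ Z, rate k3*(cs3 - [Z]) while solid is left; crystals form when [Z] > cs3 (solubility = 2.10 mM, k = 0.260 s⁻¹)
    Z ⇌ E (K = 2.20, k = 0.0300 s⁻¹)
    2 E → L (k = 7.20 M⁻¹ s⁻¹)
    E → G (k = 0.0600 s⁻¹)

With Z + J → Q struck out, midnight ends at 69.0%. Read again from south-west to dusk, the toll is 0.0640 mM⁻¹, higher than my 0.0376 mM⁻¹.

Carried to a neighbour of dusk, charged with 0.020 M of J and otherwise the same, that toll predicts 37.1%. The computed neighbour gives 38.2%.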